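## The problem

The target is (1E,5S,6S,7R,8R,10R)-5-acetoxy-10-hydroxy-8-tigloyloxygermacra-1,4(15),11(13)-trien-12,6-olide; germacrane numbering is used throughout. Its ten-membered carbocycle C1–C10 is trans-fused along C6–C7 to an α-methylene-γ-butyrolactone (O6, C12, C11, C13) and carries an E-alkene at C1=C2 and an exocyclic methylene at C4=C15. A synthesis has to close this medium ring against both strain and entropy, so the ring-closing step should create functionality or stereochemistry at the same time. Of the five stereocentres, C5 and C6 form a threo diol (trans on the ring) that maps onto L-tartaric acid, and C7 is next to C6 and can be induced by it. C10, a fully substituted carbinol, is insulated from C5–C7 by C1–C4 and cannot be relayed from them in an open chain, but once it exists its hydroxyl can control C8, to which it is 1,3-anti. Four neighbouring oxygens must end in four different states: acetate at O5, lactone at O6, tiglate at O8 and a free hydroxyl at O10. The α-methylene lactone does not survive nucleophiles, hydride or strong base, the two esters do not survive enolate chemistry, the tertiary allylic alcohol at C10 ionises in acid, the skipped C1=C2/C4=C15 diene can move into conjugation, and C7 is epimerisable whenever C8 is a carbonyl. The feature that makes the key step possible is the triad C8(O)–C9H2–C10(O)(CH3): it is the retron of a 2-isoxazoline with C8 as the C=N carbon and its oxygen on C10, and because C10 also carries the C1=C2 vinyl group, the dipolarophile is the terminal C9=C10 bond of a 2-methyl-1,3-diene tied to a C8 nitrile oxide through C1–C7.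

## Retrosynthesis

**Ester and lactone C–O bonds.** The O5 acetyl is cut first, to hydroxy lactone 32, because acetylating a secondary allylic alcohol beside a tertiary one needs no protection and is the mildest possible last step. The lactone C12–O6 bond is cut next, to the bis(triethylsilyl) acid 31. When O5 and O6 are released together, only O6 can reach C12 through a five-membered ring, so lactonisation tells the two tartrate oxygens apart without a protecting-group step. Freeing O5 and O6 from an acetonide with acid at this stage was set aside because the C10 tertiary allylic alcohol is then present; silyl ethers ask only for buffered HF.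

**C11=C13 and the C12 oxidation level.** C13 is cut from C11 at the aldehyde level: acid 31 comes from enal 30, 30 from aldehyde 29 by α-methylenation, and 29 from the primary silyl ether 28. Methylenating the finished lactone through its enolate would expose the tiglate to strong base and was rejected; an aldehyde needs only an iminium salt and a tertiary amine. Compound 28 is simpler by the whole lactone unit, and the forward steps must leave one ester and a free tertiary alcohol untouched.

**C8.** The O8–acyl bond is cut to diol 26 and tiglic acid 27. The tiglate doubles as the protecting group for O8 during the C12 oxidations and is introduced while O5 and O6 are silylated and O10 is tertiary, so no selectivity problem arises. The C8–H bond is then cut to β-hydroxy ketone 25: intramolecular hydride delivery from O10 gives the 1,3-anti diol, so C10 controls C8. The ketone comes from isoxazoline 24 by N–O cleavage.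

**C4=C15 and the protecting-group exchange.** The C4=C15 bond is cut to ketone 23, which goes back through triol 22 to cycloadduct 21. Methylenation is placed before the isoxazoline is opened because the molecule then holds no ester, no free hydroxyl and no second carbonyl, and a non-basic titanium reagent can be used on a ketone flanked by an allylic methylene and an oxygenated carbon. The same stage is the only one that tolerates aqueous acid, so the acetonide, the C4 ketal and the C12 silyl ether of 21 are all removed there (22) and replaced by triethylsilyl ethers (23).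

**Key disconnection.** Cutting C8–C9 and O–C10 of 21 leads to nitrile oxide 20, made in the flask from hydroximoyl chloride 19 and aldoxime 18. Against its neighbours (closure at C1=C2 by olefination or metathesis, at C2–C3 by cross-coupling, at C5–C6 or C6–C7 by carbonyl chemistry), this cut has the merit that the ring closure itself creates the quaternary C10–O bond and stores the C8 oxygen as the C=N group. No stereocentre remote from the tartrate unit then has to be built in an open chain; 18 is acyclic with three stereocentres, all within C5–C7. The forward reaction must: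
- prefer the terminal C9=C10 bond in the bridged ten-membered mode over dimerisation of the dipole and over the internal C1=C2 bond, which could be reached in a fused seven-membered mode;
- choose one face of C10;
- meet no other dipolarophile, which is why C4 is a ketal and C11 is saturated.

A dimethyl ketal is preferred to a cyclic one because an α-oxygenated dioxolane would need forcing acid for its removal.

**Diene.** The oxime 18 is traced to aldehyde 17 and triethylsilyl ether 16. The C1=C2 bond of 16 is cut by a Julia–Kocienski olefination into sulfone 14 and methacrolein 15, which brings in C1, C10, C9 and the C14 methyl in one piece and fixes the E geometry before the ring is closed. A Wittig reaction of a C2 aldehyde with a methallyl ylide would be less E-selective, and a cross-coupling would need a vinyl metal that does not survive the ozonolysis used earlier.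

**C8 from a vinyl group.** C8 of 14 is the surviving carbon of a vinyl group: 14 comes from alcohol 13, 13 from aldehyde 12 by reduction, and 12 from alkene 11 by ozonolysis. Ozone would destroy the diene, so this cleavage precedes the olefination, and the C8 oxygen is carried through as a triethylsilyl ether that can later be oxidised directly. Sulfone 11 goes back through sulfide 10 to alcohol 9 and ester 8 by functional-group changes.

**C7.** The C7–C8 bond of 8 is cut by conjugate addition to E-enoate 7; the C6 oxygen directs the vinyl group to the anti face, so the tartrate unit sets C7. The C7=C11 bond of 7 is cut by a Horner–Wadsworth–Emmons reaction to aldehyde 6, made in the flask from Weinreb amide 5. An enolate alkylation at C7 was not pursued because an enolate with the C6 acetonide oxygen in the β-position would eliminate.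

**C2–C4 chain and start.** Ketal 5 comes from ketone 4. The C3–C4 and C2–S bonds of 4 are cut together: a vinyl nucleophile adds once to the C2-symmetric bis-Weinreb amide 2, and the resulting vinyl ketone 3 is trapped by a tetrazolyl thiol. This desymmetrises the tartrate unit in one operation and places sulfur on C2 for the later olefination. Diamide 2 is made from commercially available dimethyl 2,3-O-isopropylidene-L-tartrate 1, whose carbinol carbons become C5 and C6 and whose carboxyl carbons become C4 and C7.

## Roads not taken

**Alternative 1:** allylstannane–aldehyde closure at C5–C6.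
- Cut and key step: BF3·OEt2 would activate a C6 aldehyde for SE2' attack by a γ-silyloxyallylstannane in the same chain (tin on C15, enol ether carbon C5). C5–C6 forms, the ring closes and the C4=C15 methylene appears as tin leaves, giving A1.
- Merits: one step closes the ring, installs the exocyclic methylene and creates both carbinol centres, and γ-oxygenated allylstannanes under Lewis acid normally give the syn (threo) 1,2-diol pattern the target needs. A1 also emerges with O5 and O6 already differentiated and with no masked methylene to unveil, which is better than the chosen plan.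
- Weak points: C7, C8 and above all the remote quaternary C10 must be made independently in an open chain. The α-branched, β-oxygenated C6 aldehyde is prone to epimerisation and elimination. BF3 meets a tertiary allylic silyl ether at C10. The enol ether geometry and the facial selectivity at C6 relative to C7 are both uncontrolled variables in a ten-membered closure.
- Comparison: the chosen plan sets against it the free supply of C5/C6 from tartrate, a ring closure that itself makes C10 and encodes C8, and no stoichiometric tin.

**Alternative 2:** [2,3]-Wittig ring contraction forming C6–C7.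
- Cut and key step: LiN(SiMe3)2 (or Bu2BOTf with a tertiary amine) would enolise an α-allyloxy ketone at C6 inside a thirteen-membered ether. The [2,3] shift forms C6–C7, breaks O–C13, contracts the ring to ten members, and the released C6 alkoxide lactonises onto the C12 ester to give A2.
- Merits: the thirteen-membered ether is much easier to close than a ten-membered carbocycle, and A2 arrives with the α-methylene lactone complete. The chosen plan spends four steps (21–24) on that unit, so this road is clearly better there.
- Weak points: the C6/C7 relationship depends on enolate geometry and on the transition state inside a macrocycle. The C5 ketone of A2 still has to be reduced stereoselectively beside the lactone. The base meets two Michael acceptors (the C4=C15 enone and the acrylate). C8 and C10 must again be set separately, and the sensitive lactone has to be carried through reduction, desilylation and two acylations.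
- Comparison: the chosen plan has the longer endgame, but C5, C6 and C7 rest on tartrate and on a well-understood acyclic addition and not on untested macrocyclic control.

**Alternative 3:** allyl–vinyl Stille closure at C2–C3.
- Cut and key step: Pd2(dba)3 (zerovalent palladium) with AsPh3 would ionise an allylic chloride whose allyl unit is symmetric about C4, and couple it with an E-vinylstannane at C2 to give A3.
- Merits: the ring closes last, no stereocentre is created in the closure so none can go wrong there, the E geometry comes from the stannane, and only desilylation and acetylation follow A3. In post-cyclisation economy this road is better than the chosen one.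
- Weak points: a ten-membered Stille closure competes with oligomerisation and protodestannylation. The α-methylene lactone, the tiglate and an allylic C5 oxygen are all exposed to palladium. Every one of the five stereocentres, including the tertiary allylic carbinol bearing the vinylstannane, has to be made in an open chain, and the lactone has to be carried through that whole assembly.
- Comparison: the chosen plan sets against it a ring closure that pays for C10 and, through it, C8, and a start from a C2-symmetric commodity chemical. It concedes eleven steps after the ring is closed.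

Key step: step 14

## Route

Remark: atoms carry germacrane numbers (C1–C15) throughout, and diester 1 is taken as the commercial acetonide of dimethyl L-tartrate.

Step 1
Reactants: 1 dimethyl (4R,5R)-2,2-dimethyl-1,3-dioxolane-4,5-dicarboxylate
Product: 2 (4R,5R)-N4,N5-dimethoxy-N4,N5,2,2-tetramethyl-1,3-dioxolane-4,5-dicarboxamide (bis-Weinreb amide)
Conditions: MeNHOMe·HCl, iPrMgCl, THF, −20 → 0 °C
Reagents that add atoms: N,O-dimethylhydroxylamine hydrochloride, CNOC.Cl
Why: Aminolysis of both esters by the chloromagnesium amide (Weinreb amide formation); the carbinol centres are not enolised under these conditions and the trans-dioxolane is in any case the more stable arrangement.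

Step 2
Reactants: 2 bis-Weinreb amide
Product: 4 keto sulfide (C4 ketone; C2 1-phenyl-1H-tetrazol-5-yl sulfide; C7 Weinreb amide), via vinyl ketone 3 (not isolated)
Conditions: CH2=CHMgBr (1.2 equiv), THF, −20 °C; then 1-phenyl-1H-tetrazole-5-thiol (3 equiv), −20 °C → rt
Reagents that add atoms: vinylmagnesium bromide, C=C[Mg]Br; 1-phenyl-1H-tetrazole-5-thiol, SC1=NN=NN1c1ccccc1
Why: Weinreb ketone synthesis followed by thia-Michael addition in one flask: the chelated tetrahedral intermediate stops the Grignard reagent at one addition per amide, a single equivalent favours the mono-ketone of the C2-symmetric diamide, and the acidic thiol both releases enone 3 and traps it at sulfur before the liberated hydroxylamine can add.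

Step 3
Reactants: 4 keto sulfide
Product: 5 dimethyl ketal (C4 dimethyl ketal; C2 sulfide; C7 Weinreb amide)
Conditions: MeOSiMe3, Me3SiOTf (cat.), CH2Cl2, −78 → −30 °C; pyridine quench
Reagents that add atoms: methoxytrimethylsilane, CO[Si](C)(C)C
Why: Noyori ketalisation with an alkoxysilane converts the α-oxygenated ketone into its dimethyl ketal at low temperature without opening the acetonide; the ketal removes the acidity of C3–H and keeps C4 from acting as an electrophile or later as a dipolarophile.

Step 4
Reactants: 5 dimethyl ketal
Product: 7 E-enoate (ethyl ester at C12; C7=C11 alkene), via C7 aldehyde 6 (not isolated)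
Conditions: iBu2AlH (1.3 equiv), THF, −78 °C; MeOH; then (EtO)2P(O)CH2CO2Et/NaH, THF, −78 °C → rt
Reagents that add atoms: triethyl phosphonoacetate, CCOC(=O)CP(=O)(OCC)OCC
Why: Partial reduction of the Weinreb amide and Horner–Wadsworth–Emmons olefination in one flask, so that the epimerisable α-alkoxy aldehyde 6 is never handled; the stabilised phosphonate anion gives the E-enoate.

Step 5
Reactants: 7 E-enoate
Product: 8 ethyl (3R)-3-(dioxolanyl)pent-4-enoate (vinyl group on C7; 7R)
Conditions: CH2=CHMgBr (3 equiv), CuI (0.3 equiv), Me3SiCl (3 equiv), THF, −78 → −40 °C; aq. NH4Cl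
Reagents that add atoms: vinylmagnesium bromide, C=C[Mg]Br
Why: Copper-catalysed conjugate addition of a Grignard reagent accelerated by Me3SiCl; the γ-alkoxy E-enoate reacts through the conformer in which the C6–O bond is anti to the incoming nucleophile (modified Felkin–Anh model, as known for dioxolanyl acrylates), so the vinyl group, the future C8, enters anti to O6 and C7 is set as R under control of C6.

Step 6
Reactants: 8 ester
Product: 9 primary alcohol (C12 OH)
Conditions: iBu2AlH (2.5 equiv), CH2Cl2, −78 → 0 °C
Reagents that add atoms: none
Why: Reduction of the ester to the primary alcohol by excess aluminium hydride; sulfide, ketal, acetonide and the terminal alkene are inert.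

Step 7
Reactants: 9 primary alcohol
Product: 10 tert-butyldimethylsilyl ether (C12 OTBS)
Conditions: tBuMe2SiCl, imidazole, DMF, rt
Reagents that add atoms: tert-butyldimethylsilyl chloride, CC(C)(C)[Si](C)(C)Cl
Why: Standard silylation of a primary alcohol; this ether has to outlast the later direct oxidation of a triethylsilyl ether.

Step 8
Reactants: 10 sulfide
Product: 11 sulfone (C2 1-phenyl-1H-tetrazol-5-yl sulfone)
Conditions: (NH4)6Mo7O24·4H2O (0.1 equiv), 30% H2O2, EtOH, 0 °C → rt
Reagents that add atoms: hydrogen peroxide, OO
Why: Molybdate-catalysed peroxide oxidation of the sulfide to the sulfone; a monosubstituted alkene is not epoxidised under these conditions, and the sulfide has to be gone before ozone is used.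

Step 9
Reactants: 11 sulfone
Product: 13 primary alcohol (C8 OH; 7R), via C8 aldehyde 12 (not isolated)
Conditions: O3, CH2Cl2/MeOH (4:1), −78 °C; then NaBH4, −78 → 0 °C
Reagents that add atoms: ozone, [O-][O+]=O
Why: Ozonolysis of the only alkene with reductive work-up converts the vinyl group into the C8 hydroxymethyl group without touching C7; aldehyde 12 is reduced at low temperature, faster than hydride can attack the heteroaryl sulfone.

Step 10
Reactants: 13 primary alcohol
Product: 14 triethylsilyl ether (C8 OTES; C12 OTBS; C2 sulfone)
Conditions: Et3SiCl, imidazole, CH2Cl2, 0 °C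
Reagents that add atoms: chlorotriethylsilane, CC[Si](Cl)(CC)CC
Why: Silylation of the primary alcohol; the triethylsilyl group masks C8 during the olefination and is chosen because it can later be oxidised directly in the presence of the tert-butyldimethylsilyl ether.

Step 11
Reactants: 14 sulfone; 15 methacrolein
Product: 16 (E)-2-methyl-1,3-diene (C1=C2 E; C9=C10 terminal)
Conditions: KN(SiMe3)2 (1.1 equiv), DME, −60 °C; then 15 (3 equiv), −60 °C → rt
Reagents that add atoms: none
Why: Julia–Kocienski olefination: the potassium sulfonyl carbanion adds to the aldehyde, and Smiles rearrangement with loss of SO2 and the tetrazololate gives the alkene; a 1-phenyltetrazolyl sulfone with a potassium base in DME favours the E-alkene, which fixes the C1=C2 geometry of the target.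

Step 12
Reactants: 16 triethylsilyl ether
Product: 17 C8 aldehyde (7S by priority change; same spatial arrangement)
Conditions: (COCl)2, DMSO, CH2Cl2, −78 → −40 °C; then Et3N, −78 → 0 °C
Reagents that add atoms: none
Why: Swern conditions cleave and oxidise a primary triethylsilyl ether directly to the aldehyde while the primary tert-butyldimethylsilyl ether is kept; the diene and the ketal are inert, and the α-branched aldehyde is used at once.

Step 13
Reactants: 17 aldehyde
Product: 18 (E)-aldoxime (C8 oxime; C5/C6 acetonide; C4 dimethyl ketal; C12 OTBS; diene)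
Conditions: NH2OH·HCl, pyridine, EtOH, 0 °C → rt
Reagents that add atoms: hydroxylamine hydrochloride, NO.Cl
Why: Condensation of the aldehyde with hydroxylamine under buffered conditions that do not epimerise C7 and do not touch the ketal or the acetonide.

Step 14
Reactants: 18 aldoxime
Product: 21 isoxazoline-bridged (E)-cyclodecene (5R,6S,7R,10R), via hydroximoyl chloride 19 (not isolated), via nitrile oxide 20 (not isolated)
Conditions: NCS (1.05 equiv), DMF, 0 °C → rt; then syringe-pump addition (12 h) to Et3N (3 equiv) in CH2Cl2, 40 °C, 1 mM final concentration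
Reagents that add atoms: none
Why: NCS chlorinates the aldoxime to hydroximoyl chloride 19 and Et3N eliminates HCl to nitrile oxide 20, which is kept near 1 mM by slow addition so that ring closure can compete with furoxan formation. The dipole adds in a concerted (3+2) fashion across the terminal C9=C10 bond of the s-trans diene, carbon to the unsubstituted C9 and oxygen to the substituted C10, the normal regiochemistry for a 1,1-disubstituted alkene; the closest known reaction type is the macrocyclising intramolecular nitrile oxide–alkene cycloaddition to bridged isoxazolines, established for rings of twelve or more members. Two rings close together in the bridged mode: the ten-membered carbocycle through the C8–C9 bond and the isoxazoline through the O–C10 bond, with C8 and C10 as bridgeheads of a bicyclo[7.2.1] frame large enough to hold the bridgehead C=N. C10 is the only new stereocentre and is fixed by the face of the alkene that the dipole reaches: with C7–H eclipsing the nitrile oxide axis and the trans-dioxolane holding C4 and C7 apart, the N–O unit is expected to cross the ring face opposite the C7 side chain, which places oxygen on the Re face of C10 and gives 10R. The selectivity the step needs is threefold: ring closure over dimerisation (dilution), the terminal over the internal alkene (the E-1,2-disubstituted C1=C2 bond is intrinsically the much poorer dipolarophile, although its fused seven-membered mode is entropically easier and remains the main competitor), and one face of C10 (conformation only). C4 as a ketal and a saturated C11 leave no further dipolarophile in the molecule.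

Step 15
Reactants: 21 cycloadduct
Product: 22 keto triol (C4 ketone; C5, C6 and C12 hydroxyls; isoxazoline intact)
Conditions: AcOH/H2O/THF (3:1:1), 45 °C
Reagents that add atoms: water, O
Why: Aqueous acetic acid hydrolyses the acetonide, the dimethyl ketal and the primary silyl ether in one operation, at the one stage of the route that carries no ester, no tertiary allylic alcohol and no exocyclic alkene; the isoxazoline is stable to these conditions.

Step 16
Reactants: 22 keto triol
Product: 23 tris(triethylsilyl) ether (C5, C6 and C12 OTES; C4 ketone)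
Conditions: Et3SiCl, imidazole, DMAP (cat.), DMF, 0 °C → rt
Reagents that add atoms: chlorotriethylsilane, CC[Si](Cl)(CC)CC
Why: Silylation of one primary and two secondary hydroxyls with the silyl chloride and imidazole, which does not convert the ketone into a silyl enol ether as a silyl triflate with an amine could.

Step 17
Reactants: 23 ketone
Product: 24 exocyclic alkene (C4=C15; 5S by priority change)
Conditions: Cp2TiMe2 (3 equiv), toluene/THF, 70 °C, dark
Reagents that add atoms: dimethyltitanocene, C[Ti](C)(C1C=CC=C1)C1C=CC=C1
Why: Petasis methylenation: thermolysis of Cp2TiMe2 gives the titanium methylidene, which turns the ketone into the C4=C15 methylene through an oxatitanacyclobutane; the reagent is non-basic, so the ketone flanked by the allylic C3 and the oxygenated C5 is neither conjugated nor epimerised.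

Step 18
Reactants: 24 isoxazoline
Product: 25 β-hydroxy ketone (C8 ketone; C10 tertiary alcohol)
Conditions: Mo(CO)6 (1.2 equiv), MeCN/H2O (15:1), 80 °C
Reagents that add atoms: water, O
Why: Mo(CO)6 cleaves the N–O bond reductively and water hydrolyses the resulting β-hydroxy imine to the ketone; unlike hydrogenolysis this leaves both alkenes untouched, and it reveals the C10 alcohol with the configuration set in step 14.

Step 19
Reactants: 25 β-hydroxy ketone
Product: 26 anti-1,3-diol (8R,10R)
Conditions: Me4NBH(OAc)3 (6 equiv), MeCN/AcOH (1:1), −30 → −20 °C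
Reagents that add atoms: none
Why: Evans–Saksena reduction: the C10 hydroxyl exchanges an acetate on boron and delivers hydride intramolecularly through a six-membered transition state to the face of the C8 carbonyl on which O10 lies, so the new hydroxyl is anti to O10 (8R); C10 controls C8.

Step 20
Reactants: 26 diol; 27 tiglic acid
Product: 28 C8 tiglate (C10 OH free)
Conditions: 27, 2,4,6-trichlorobenzoyl chloride, Et3N, THF, rt; then 26, DMAP, toluene, rt
Reagents that add atoms: none
Why: Yamaguchi esterification: the mixed anhydride acylates the secondary C8 hydroxyl under DMAP catalysis while the tertiary C10 hydroxyl does not react, and the E geometry of the tiglate is not at risk.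

Step 21
Reactants: 28 tris(triethylsilyl) ether
Product: 29 C12 aldehyde
Conditions: (COCl)2, DMSO, CH2Cl2, −78 → −40 °C; then Et3N, −78 → 0 °C
Reagents that add atoms: none
Why: Swern conditions cleave and oxidise only the primary triethylsilyl ether; the two secondary silyl ethers, the ester and the tertiary alcohol are unchanged.

Step 22
Reactants: 29 aldehyde
Product: 30 α-methylene aldehyde (C11=C13)
Conditions: CH2=NMe2+ I− (Eschenmoser's salt), Et3N, CH2Cl2, rt
Reagents that add atoms: Eschenmoser's salt, C=[N+](C)C.[I-]
Why: Mannich reaction of the aldehyde with the iminium salt and elimination of dimethylamine in the same flask give the α-methylene aldehyde; this brings in C13 under conditions that the tiglate tolerates, which an ester or lactone enolate would not.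

Step 23
Reactants: 30 enal
Product: 31 α-methylene acid (C12 CO2H)
Conditions: NaClO2, NaH2PO4, 2-methyl-2-butene, tBuOH/H2O, 0 °C → rt
Reagents that add atoms: sodium chlorite, [Na+].[O-]Cl=O
Why: Pinnick oxidation of the enal to the acrylic acid; the excess of scavenger alkene removes hypochlorous acid before it can add to the three alkenes of the substrate.

Step 24
Reactants: 31 acid
Product: 32 hydroxy lactone (trans-fused α-methylene-γ-lactone; C5 OH)
Conditions: HF·pyridine, pyridine, THF, 0 °C → rt
Reagents that add atoms: none
Why: Fluoride removes both secondary silyl ethers; of the two hydroxyls set free only O6 can form a five-membered lactone with C12, so lactonisation differentiates O6 from O5 without a protecting group, and the buffered reagent spares the tertiary allylic alcohol.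

Step 25
Reactants: 32 hydroxy lactone
Product: 33 target
Conditions: Ac2O, pyridine, CH2Cl2, 0 °C → rt
Reagents that add atoms: acetic anhydride, CC(=O)OC(C)=O
Why: Acetylation of the secondary allylic C5 hydroxyl; the tertiary C10 hydroxyl is not acylated without a forcing catalyst.

## Compound list

1 | dimethyl (4R,5R)-2,2-dimethyl-1,3-dioxolane-4,5-dicarboxylate (dimethyl 2,3-O-isopropylidene-L-tartrate) | COC(=O)[C@@H]1OC(C)(C)O[C@H]1C(=O)OC | starting material
2 | (4R,5R)-N4,N5-dimethoxy-N4,N5,2,2-tetramethyl-1,3-dioxolane-4,5-dicarboxamide | CON(C)C(=O)[C@@H]1OC(C)(C)O[C@H]1C(=O)N(C)OC | intermediate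
3 | (4R,5R)-5-acryloyl-N-methoxy-N,2,2-trimethyl-1,3-dioxolane-4-carboxamide (formed in the flask) | CON(C)C(=O)[C@@H]1OC(C)(C)O[C@H]1C(=O)C=C | intermediate
4 | (4R,5R)-N-methoxy-N,2,2-trimethyl-5-[3-(1-phenyl-1H-tetrazol-5-ylsulfanyl)propanoyl]-1,3-dioxolane-4-carboxamide | CON(C)C(=O)[C@@H]1OC(C)(C)O[C@H]1C(=O)CCSC2=NN=NN2c3ccccc3 | intermediate
5 | (4R,5R)-5-[1,1-dimethoxy-3-(1-phenyl-1H-tetrazol-5-ylsulfanyl)propyl]-N-methoxy-N,2,2-trimethyl-1,3-dioxolane-4-carboxamide | CON(C)C(=O)[C@@H]1OC(C)(C)O[C@H]1C(OC)(OC)CCSC2=NN=NN2c3ccccc3 | intermediate
6 | (4R,5R)-5-[1,1-dimethoxy-3-(1-phenyl-1H-tetrazol-5-ylsulfanyl)propyl]-2,2-dimethyl-1,3-dioxolane-4-carbaldehyde (formed in the flask) | O=C[C@@H]1OC(C)(C)O[C@H]1C(OC)(OC)CCSC2=NN=NN2c3ccccc3 | intermediate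
7 | ethyl (2E)-3-{(4S,5R)-5-[1,1-dimethoxy-3-(1-phenyl-1H-tetrazol-5-ylsulfanyl)propyl]-2,2-dimethyl-1,3-dioxolan-4-yl}prop-2-enoate | CCOC(=O)/C=C/[C@@H]1OC(C)(C)O[C@H]1C(OC)(OC)CCSC2=NN=NN2c3ccccc3 | intermediate
8 | ethyl (3R)-3-{(4S,5R)-5-[1,1-dimethoxy-3-(1-phenyl-1H-tetrazol-5-ylsulfanyl)propyl]-2,2-dimethyl-1,3-dioxolan-4-yl}pent-4-enoate | C=C[C@@H](CC(=O)OCC)[C@@H]1OC(C)(C)O[C@H]1C(OC)(OC)CCSC2=NN=NN2c3ccccc3 | intermediate
9 | (3R)-3-{(4S,5R)-5-[1,1-dimethoxy-3-(1-phenyl-1H-tetrazol-5-ylsulfanyl)propyl]-2,2-dimethyl-1,3-dioxolan-4-yl}pent-4-en-1-ol | C=C[C@@H](CCO)[C@@H]1OC(C)(C)O[C@H]1C(OC)(OC)CCSC2=NN=NN2c3ccccc3 | intermediate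
10 | tert-butyldimethylsilyl ether of 9 (C12 OTBS; C2 sulfide; C7 vinyl) | C=C[C@@H](CCO[Si](C)(C)C(C)(C)C)[C@@H]1OC(C)(C)O[C@H]1C(OC)(OC)CCSC2=NN=NN2c3ccccc3 | intermediate
11 | sulfone of 10 (C2 1-phenyl-1H-tetrazol-5-ylsulfonyl; C12 OTBS; C7 vinyl) | C=C[C@@H](CCO[Si](C)(C)C(C)(C)C)[C@@H]1OC(C)(C)O[C@H]1C(OC)(OC)CCS(=O)(=O)C2=NN=NN2c3ccccc3 | intermediate
12 | (2S)-4-(tert-butyldimethylsilyloxy)-2-{(4S,5R)-5-[1,1-dimethoxy-3-(1-phenyl-1H-tetrazol-5-ylsulfonyl)propyl]-2,2-dimethyl-1,3-dioxolan-4-yl}butanal (formed in the flask) | O=C[C@@H](CCO[Si](C)(C)C(C)(C)C)[C@@H]1OC(C)(C)O[C@H]1C(OC)(OC)CCS(=O)(=O)C2=NN=NN2c3ccccc3 | intermediate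
13 | (2R)-4-(tert-butyldimethylsilyloxy)-2-{(4S,5R)-5-[1,1-dimethoxy-3-(1-phenyl-1H-tetrazol-5-ylsulfonyl)propyl]-2,2-dimethyl-1,3-dioxolan-4-yl}butan-1-ol | OC[C@@H](CCO[Si](C)(C)C(C)(C)C)[C@@H]1OC(C)(C)O[C@H]1C(OC)(OC)CCS(=O)(=O)C2=NN=NN2c3ccccc3 | intermediate
14 | triethylsilyl ether of 13 (C8 OTES; C12 OTBS; C2 sulfone) | CC[Si](CC)(CC)OC[C@@H](CCO[Si](C)(C)C(C)(C)C)[C@@H]1OC(C)(C)O[C@H]1C(OC)(OC)CCS(=O)(=O)C2=NN=NN2c3ccccc3 | intermediate
15 | methacrolein (2-methylprop-2-enal) | C=C(C)C=O | starting material
16 | (2R)-4-(tert-butyldimethylsilyloxy)-2-{(4S,5R)-5-[(3E)-1,1-dimethoxy-5-methylhexa-3,5-dienyl]-2,2-dimethyl-1,3-dioxolan-4-yl}butyl triethylsilyl ether | CC[Si](CC)(CC)OC[C@@H](CCO[Si](C)(C)C(C)(C)C)[C@@H]1OC(C)(C)O[C@H]1C(OC)(OC)C/C=C/C(C)=C | intermediate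
17 | (2S)-4-(tert-butyldimethylsilyloxy)-2-{(4S,5R)-5-[(3E)-1,1-dimethoxy-5-methylhexa-3,5-dienyl]-2,2-dimethyl-1,3-dioxolan-4-yl}butanal | O=C[C@@H](CCO[Si](C)(C)C(C)(C)C)[C@@H]1OC(C)(C)O[C@H]1C(OC)(OC)C/C=C/C(C)=C | intermediate
18 | (1E,2R)-4-(tert-butyldimethylsilyloxy)-2-{(4S,5R)-5-[(3E)-1,1-dimethoxy-5-methylhexa-3,5-dienyl]-2,2-dimethyl-1,3-dioxolan-4-yl}butanal oxime | O/N=C/[C@@H](CCO[Si](C)(C)C(C)(C)C)[C@@H]1OC(C)(C)O[C@H]1C(OC)(OC)C/C=C/C(C)=C | intermediate
19 | (2S)-4-(tert-butyldimethylsilyloxy)-2-{(4S,5R)-5-[(3E)-1,1-dimethoxy-5-methylhexa-3,5-dienyl]-2,2-dimethyl-1,3-dioxolan-4-yl}-N-hydroxybutanimidoyl chloride (formed in the flask) | ON=C(Cl)[C@@H](CCO[Si](C)(C)C(C)(C)C)[C@@H]1OC(C)(C)O[C@H]1C(OC)(OC)C/C=C/C(C)=C | intermediate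
20 | (2R)-4-(tert-butyldimethylsilyloxy)-2-{(4S,5R)-5-[(3E)-1,1-dimethoxy-5-methylhexa-3,5-dienyl]-2,2-dimethyl-1,3-dioxolan-4-yl}butanenitrile oxide (formed in the flask) | [O-][N+]#C[C@@H](CCO[Si](C)(C)C(C)(C)C)[C@@H]1OC(C)(C)O[C@H]1C(OC)(OC)C/C=C/C(C)=C | intermediate
21 | (1E,5R,6S,7R,10R)-cyclodecene bridged from C8 to C10 by C=N–O (isoxazoline, C9 as its CH2), with 10-methyl, C5/C6 acetonide, C4 dimethyl ketal and 7-(2-tert-butyldimethylsilyloxyethyl) | C[C@]12CC(=NO1)[C@@H](CCO[Si](C)(C)C(C)(C)C)[C@@H]3OC(C)(C)O[C@H]3C(OC)(OC)C/C=C/2 | intermediate
22 | (1E,5R,6S,7R,10R)-isoxazoline-bridged cyclodecene with C4 ketone, 5,6-diol and 7-(2-hydroxyethyl) | C[C@]12CC(=NO1)[C@@H](CCO)[C@H](O)[C@@H](O)C(=O)C/C=C/2 | intermediate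
23 | tris(triethylsilyl) ether of 22 (C5, C6 and C12 OTES; C4 ketone) | C[C@]12CC(=NO1)[C@@H](CCO[Si](CC)(CC)CC)[C@H](O[Si](CC)(CC)CC)[C@@H](O[Si](CC)(CC)CC)C(=O)C/C=C/2 | intermediate
24 | (1E,5S,6S,7R,10R)-isoxazoline-bridged cyclodecene with C4=C15 methylene and C5, C6, C12 OTES | C[C@]12CC(=NO1)[C@@H](CCO[Si](CC)(CC)CC)[C@H](O[Si](CC)(CC)CC)[C@@H](O[Si](CC)(CC)CC)C(=C)C/C=C/2 | intermediate
25 | (1E,5S,6S,7S,10R)-10-hydroxy-10-methyl-4-methylene-5,6-bis(triethylsilyloxy)-7-(2-triethylsilyloxyethyl)cyclodec-1-en-8-one (ring numbered as germacrane) | C[C@@]1(O)CC(=O)[C@@H](CCO[Si](CC)(CC)CC)[C@H](O[Si](CC)(CC)CC)[C@@H](O[Si](CC)(CC)CC)C(=C)C/C=C/1 | intermediate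
26 | (1E,5S,6S,7R,8R,10R)-8,10-diol of 25 (anti-1,3-diol) | C[C@@]1(O)C[C@@H](O)[C@@H](CCO[Si](CC)(CC)CC)[C@H](O[Si](CC)(CC)CC)[C@@H](O[Si](CC)(CC)CC)C(=C)C/C=C/1 | intermediate
27 | tiglic acid ((2E)-2-methylbut-2-enoic acid) | C/C=C(\C)C(=O)O | starting material
28 | 8-O-tiglate of 26 (C10 OH free; C5, C6, C12 OTES) | C[C@@]1(O)C[C@@H](OC(=O)/C(C)=C/C)[C@@H](CCO[Si](CC)(CC)CC)[C@H](O[Si](CC)(CC)CC)[C@@H](O[Si](CC)(CC)CC)C(=C)C/C=C/1 | intermediate
29 | C12 aldehyde (7-(2-oxoethyl); C8 tiglate; C5, C6 OTES; C10 OH) | C[C@@]1(O)C[C@@H](OC(=O)/C(C)=C/C)[C@@H](CC=O)[C@H](O[Si](CC)(CC)CC)[C@@H](O[Si](CC)(CC)CC)C(=C)C/C=C/1 | intermediate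
30 | α-methylene aldehyde (7-(3-oxoprop-1-en-2-yl); C8 tiglate; C5, C6 OTES; C10 OH) | C[C@@]1(O)C[C@@H](OC(=O)/C(C)=C/C)[C@@H](C(=C)C=O)[C@H](O[Si](CC)(CC)CC)[C@@H](O[Si](CC)(CC)CC)C(=C)C/C=C/1 | intermediate
31 | α-methylene acid (7-(1-carboxyethenyl); C8 tiglate; C5, C6 OTES; C10 OH) | C[C@@]1(O)C[C@@H](OC(=O)/C(C)=C/C)[C@@H](C(=C)C(=O)O)[C@H](O[Si](CC)(CC)CC)[C@@H](O[Si](CC)(CC)CC)C(=C)C/C=C/1 | intermediate
32 | (1E,5S,6S,7R,8R,10R)-5,10-dihydroxy-8-tigloyloxygermacra-1,4(15),11(13)-trien-12,6-olide | C=C1C(=O)O[C@H]2[C@H]1[C@H](OC(=O)/C(C)=C/C)C[C@@](C)(O)/C=C/CC(=C)[C@@H]2O | intermediate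
33 | (1E,5S,6S,7R,8R,10R)-5-acetoxy-10-hydroxy-8-tigloyloxygermacra-1,4(15),11(13)-trien-12,6-olide | C=C1C(=O)O[C@H]2[C@H]1[C@H](OC(=O)/C(C)=C/C)C[C@@](C)(O)/C=C/CC(=C)[C@@H]2OC(C)=O | target

## Step count and least certain steps

Total: 25 steps. Longest linear sequence: 25 steps from 1 (15 and 27 enter as purchased reagents).

**Step 14 (key step).** Four things can go wrong:
- dimerisation or oligomerisation of the nitrile oxide outrunning a strained ten-membered closure;
- cycloaddition at the internal C1=C2 bond in the fused seven-membered mode, which is entropically much easier although that alkene is the poorer dipolarophile;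
- low facial selectivity at C10, which rests on conformation only;
- epimerisation of C7 in the nitrile oxide under Et3N.

Fallback: the cycloaddition would be made intermolecular and the ring closed by olefination at C1=C2, so that no diene is present when the dipole is generated. It sets out from aldehyde 12, this time isolated by a dimethyl sulfide work-up of the ozonolysis of 11. Condensation with hydroxylamine would give the sulfone oxime F1. NCS and Et3N in the presence of excess 2-methylprop-2-en-1-ol would give the 5-hydroxymethyl-5-methylisoxazoline F2; C8–C9 and O–C10 form with the same regiochemistry but without facial control, so the 10R epimer would have to be separated. Dess–Martin oxidation would give the non-enolisable aldehyde F3. An intramolecular Julia–Kocienski olefination (KN(SiMe3)2, DME, high dilution) between the C2 sulfone and the C1 aldehyde would then close the ring and return to 21.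

**Step 5.** Facial selectivity of the conjugate addition may be modest, because it relies on acyclic 1,2-induction from C6 alone and copper-catalysed Grignard additions are less selective than preformed cuprates. Fallback (auxiliary control), from 5: reduction with iBu2AlH and olefination with diethyl 2-(4-benzyl-2-oxo-1,3-oxazolidin-3-yl)-2-oxoethylphosphonate, using the matched enantiomer, would give the enoyl oxazolidinone F4. CH2=CHMgBr with CuBr·SMe2 would add to the magnesium-chelated s-cis imide anti to the benzyl group, the same face that C6 favours, to give the imide F5. LiBH4 would remove the auxiliary and give 9 directly, so step 6 would not be needed.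

**Step 19.** Hydride delivery across a ten-membered ring may not follow the acyclic chair model, and reduction from the other face or without selectivity would give the C8 epimer. Fallback (inversion), from 25: a chelation-controlled Narasaka–Prasad reduction (Et2BOMe, NaBH4) would be used to make the syn diol F6 on purpose, and a Mitsunobu esterification with 27 (PPh3, DIAD) would invert C8 while installing the tiglate, returning to 28.

**Step 15.** Under aqueous acid the β,γ-unsaturated α-hydroxy ketone that is set free may move its double bond into conjugation or undergo an α-ketol shift, and the allylic C10–O bond of the isoxazoline could ionise if stronger acid were needed for the ketal. Fallback (staged unmasking), from 21: transketalisation with TsOH in wet acetone would remove only the dimethyl ketal, the acetonide being held by the solvent, to give the ketone F7. Cp2TiMe2 would give the methylene compound F8. Aqueous acetic acid would then give the triol F9, which has no carbonyl group, and silylation with Et3SiCl would return to 24.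

**Step 2.** Over-addition to the second amide, conjugate addition of the liberated N,O-dimethylhydroxylamine to 3, and N- instead of S-alkylation of the ambident thiol may each erode the one-flask sequence. Fallback (stepwise, no enone), from 2: CH2=CHCH2MgBr would give the allyl ketone F10, Noyori ketalisation the ketal F11, and ozonolysis with NaBH4 work-up the alcohol F12. A Mitsunobu reaction with 1-phenyl-1H-tetrazole-5-thiol (PPh3, DIAD) would then give 5.

## Further compounds

F1 | step 14 | (1E,2R)-4-(tert-butyldimethylsilyloxy)-2-{(4S,5R)-5-[1,1-dimethoxy-3-(1-phenyl-1H-tetrazol-5-ylsulfonyl)propyl]-2,2-dimethyl-1,3-dioxolan-4-yl}butanal oxime | O/N=C/[C@@H](CCO[Si](C)(C)C(C)(C)C)[C@@H]1OC(C)(C)O[C@H]1C(OC)(OC)CCS(=O)(=O)C2=NN=NN2c3ccccc3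
F2 | step 14 | (10R)-5-hydroxymethyl-5-methyl-4,5-dihydroisoxazole carrying at C3 the C7 side chain of F1 (C12 OTBS; acetonide; C4 dimethyl ketal; C2 sulfone) | C[C@]1(CO)CC(=NO1)[C@@H](CCO[Si](C)(C)C(C)(C)C)[C@@H]2OC(C)(C)O[C@H]2C(OC)(OC)CCS(=O)(=O)C3=NN=NN3c4ccccc4
F3 | step 14 | (10R)-5-formyl-5-methyl-4,5-dihydroisoxazole analogue of F2 (C1 aldehyde; C2 sulfone) | C[C@]1(C=O)CC(=NO1)[C@@H](CCO[Si](C)(C)C(C)(C)C)[C@@H]2OC(C)(C)O[C@H]2C(OC)(OC)CCS(=O)(=O)C3=NN=NN3c4ccccc4
F4 | step 5 | 4-benzyl-3-[(2E)-3-{(4S,5R)-5-[1,1-dimethoxy-3-(1-phenyl-1H-tetrazol-5-ylsulfanyl)propyl]-2,2-dimethyl-1,3-dioxolan-4-yl}prop-2-enoyl]-1,3-oxazolidin-2-one (hand of the auxiliary not drawn here or in F5) | O=C(/C=C/[C@@H]1OC(C)(C)O[C@H]1C(OC)(OC)CCSC2=NN=NN2c3ccccc3)N4C(Cc5ccccc5)COC4=O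
F5 | step 5 | 4-benzyl-3-[(3R)-3-{(4S,5R)-5-[1,1-dimethoxy-3-(1-phenyl-1H-tetrazol-5-ylsulfanyl)propyl]-2,2-dimethyl-1,3-dioxolan-4-yl}pent-4-enoyl]-1,3-oxazolidin-2-one | C=C[C@@H](CC(=O)N1C(Cc2ccccc2)COC1=O)[C@@H]3OC(C)(C)O[C@H]3C(OC)(OC)CCSC4=NN=NN4c5ccccc5
F6 | step 19 | C8 epimer of 26 (syn-1,3-diol; 8S,10R) | C[C@@]1(O)C[C@H](O)[C@@H](CCO[Si](CC)(CC)CC)[C@H](O[Si](CC)(CC)CC)[C@@H](O[Si](CC)(CC)CC)C(=C)C/C=C/1
F7 | step 15 | isoxazoline-bridged cyclodecene with C4 ketone, C5/C6 acetonide and C12 OTBS | C[C@]12CC(=NO1)[C@@H](CCO[Si](C)(C)C(C)(C)C)[C@@H]3OC(C)(C)O[C@H]3C(=O)C/C=C/2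
F8 | step 15 | isoxazoline-bridged cyclodecene with C4=C15 methylene, C5/C6 acetonide and C12 OTBS | C[C@]12CC(=NO1)[C@@H](CCO[Si](C)(C)C(C)(C)C)[C@@H]3OC(C)(C)O[C@H]3C(=C)C/C=C/2
F9 | step 15 | isoxazoline-bridged cyclodecene with C4=C15 methylene, 5,6-diol and 7-(2-hydroxyethyl) | C[C@]12CC(=NO1)[C@@H](CCO)[C@H](O)[C@@H](O)C(=C)C/C=C/2
F10 | step 2 | (4R,5R)-5-(but-3-enoyl)-N-methoxy-N,2,2-trimethyl-1,3-dioxolane-4-carboxamide | CON(C)C(=O)[C@@H]1OC(C)(C)O[C@H]1C(=O)CC=C
F11 | step 2 | (4R,5R)-5-(1,1-dimethoxybut-3-enyl)-N-methoxy-N,2,2-trimethyl-1,3-dioxolane-4-carboxamide | CON(C)C(=O)[C@@H]1OC(C)(C)O[C@H]1C(OC)(OC)CC=C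
F12 | step 2 | (4R,5R)-5-(3-hydroxy-1,1-dimethoxypropyl)-N-methoxy-N,2,2-trimethyl-1,3-dioxolane-4-carboxamide | CON(C)C(=O)[C@@H]1OC(C)(C)O[C@H]1C(OC)(OC)CCO
A1 | alternative 1 | ten-membered carbocycle with free C6 hydroxyl, C5 and C10 triethylsilyl ethers, C8 tert-butyldimethylsilyl ether and a C7 3-(4-methoxybenzyloxy)prop-1-en-2-yl group | O[C@H]1[C@H](C(=C)COCc2ccc(OC)cc2)[C@H](O[Si](C)(C)C(C)(C)C)C[C@@](C)(O[Si](CC)(CC)CC)/C=C/CC(=C)[C@@H]1O[Si](CC)(CC)CC
A2 | alternative 2 | 5-oxo germacranolide with α-methylene lactone, C8 tert-butyldimethylsilyl ether and C10 triethylsilyl ether | C=C1C(=O)O[C@H]2[C@H]1[C@H](O[Si](C)(C)C(C)(C)C)C[C@@](C)(O[Si](CC)(CC)CC)/C=C/CC(=C)C2=O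
A3 | alternative 3 | target skeleton with C5 tert-butyldimethylsilyl ether in place of the acetate | C=C1C(=O)O[C@H]2[C@H]1[C@H](OC(=O)/C(C)=C/C)C[C@@](C)(O)/C=C/CC(=C)[C@@H]2O[Si](C)(C)C(C)(C)C
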